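If two flasks share every charge but the catalyst, I first ask whether the catalyst does more than set the speed of the clock.

| setting | Thursday's | Friday's | Saturday's |
|---|---|---|---|
| starting material | 0.600 M | 0.600 M | 0.600 M |
| coupling partner | 0.720 M | 0.720 M | 0.720 M |
| catalyst | 0.0180 M | 0.0540 M | 0.0180 M |
| time |  |  | 52 min |

| run | time / min | [product] / M |
|---|---|---|
| Thursday's run | 0.84 | 0.015 |
| Thursday's run | 1.9 | 0.032 |
| Thursday's run | 4.2 | 0.071 |
| Thursday's run | 9.4 | 0.152 |
| Thursday's run | 21 | 0.307 |
| Friday's run | 0.84 | 0.037 |
| Friday's run | 1.9 | 0.089 |
| Friday's run | 4.2 | 0.194 |
| Friday's run | 9.4 | 0.370 |
| Friday's run | 21 | 0.546 |

(scatter of a reading: 0.003 M)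

- Overall: starting material + coupling partner -> product, with catalyst as catalyst.
- Constant volume, constant temperature.
- What is held in complexes is read along with the free species.
- "The second partner" is coupling partner.
- An order is taken over about fifteen percent of the charge, up and down.

* order of the initial rate in [catalyst], near the charge of the Thursday's run, the rate being that where two percent of its starting material are product
* product in the Saturday's run at 52 min, as a share of the starting material charged

Thursday's flask reads 0.152 M of product at 9.4 min, and a straight line between Friday's readings at 1.9 min and 4.2 min reaches that amount at about 3.28 min. That is a ratio of 2.87 for a catalyst ratio of 3.00, so I read an order in catalyst of about 0.958 between these charges. The two curves therefore look like one curve run at two speeds.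

So where does Saturday's flask stand on Friday's clock? It has Thursday's charge, so, taking the order as one, I multiply its asked time by its catalyst charge and divide by Friday's catalyst charge, which gives 17.3 min. This equivalent time, the usual normalised time, is the quantity I carry.

What does Friday's flask hold then? The time falls between its readings at 9.4 min and 21 min, where the starting material left is 0.230 M and then 0.0540 M. If I let it fall exponentially between them, the decay constant is 0.125 min⁻¹, and my reckoning gives 85.8% for Saturday's flask.

The forecast gives an order of 0.95 and a share of 86%, by another route: “Saturation in starting material fits well”.

The flask gives an order of 0.99 and a share of 86.5%, both within the forecast's margins.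

    catalyst + starting material ⇌ catalyst-substrate complex, settled at all times (0.9620 M⁻¹)
    catalyst-substrate complex + coupling partner ⇌ ternary complex, settled at all times (17.80 M⁻¹)
    ternary complex → product + catalyst (1.512 min⁻¹)
    2 starting material ⇌ idle substrate dimer, settled at all times (7.080 M⁻¹)

Without the binding of two starting material into idle substrate dimer, the order in catalyst near Thursday's charge, which Saturday's flask shares, is still 0.99, so that binding is not what sets the clock and the equivalent time stays 17.3 min. What moves is the height of the curve at that time: Saturday's product goes from 86.5% to 95.1%. That binding is the main reason for the product missing from Saturday's flask at the asked time: its 8.6 percentage points make up 64% of what is missing.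

(The numbers in the tables stem from a simulated flask for an exercise; noise was put on by code.)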